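**Retrosynthetic overview**

1. The target 29 is ent-labda-8(17),13(16),14-trien-19-yl (Z)-4-hydroxycinnamate. The Z-cinnamate is built last on the C19 alcohol 24 by Still–Gennari olefination of its phosphonoacetate; the 2-substituted butadiene comes from a C12 iodide and buta-1,3-dien-2-ylmagnesium chloride.
2. The C8=C17 methylene comes from a C8 ketone (Wittig). The quaternary C4 (CH3 + C19) comes from a C4 ketone via enol triflate, methoxycarbonylation and reductive methylation.
3. Ring B is closed by Dieckmann formation of the C7–C8 bond in keto diester 11. Ring A is bought as 3-methylcyclohex-2-en-1-one, so ring A comes first and ring B second.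
4. Enabling feature: in ring B the methylene-bearing C8 lies between C7H2 and C9–H, and in ring A C4 lies next to C5–H. At the 4,8-dione oxidation level C7–C8 is an enolate–acyl bond and C5 and C9 are both α to a carbonyl and epimerizable, so only the quaternary C10 must come from asymmetric catalysis.
5. Diester 11 comes from two-directional hydroboration/oxidation of an allyl group (C6, C7 and a carbon later lost as CO2) and a 1,1-disubstituted alkenyl group (C8, C9, side chain). Both are put on the enone by asymmetric conjugate addition, enolate trapping and allylation.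

Key step: step 5

Remark: labdane numbering is used (ring A = C1–C5 and C10, ring B = C5–C10, C17 = methylene carbon on C8, C19 = oxygen-bearing carbon on C4, C20 = methyl on C10); compound 25 is taken as a catalogue reagent.

**Route**

Step 1
Reactants: 1 4-(benzyloxy)but-1-yne; 2 3-methylcyclohex-2-en-1-one
Product: 5 (R)-3-[4-(benzyloxy)but-1-en-2-yl]-3-methylcyclohex-1-en-1-yl acetate, via alkenylalane 3 (not isolated), via aluminium enolate 4 (not isolated)
Conditions: 1, i-Bu2AlH, Ni(dppp)Cl2 (3 mol %), THF, 0 → 22 °C; then 2, Cu(OTf)2 (5 mol %), chiral sulfonate-bearing N-heterocyclic carbene ligand (from its imidazolinium salt, 5.5 mol %), THF, −30 °C; then Ac2O, −30 → 0 °C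
Reagents that add atoms: acetic anhydride, CC(=O)OC(C)=O
Why: Nickel-catalysed hydroalumination puts aluminium on the internal alkyne carbon, the alkenylalane then undergoes copper-catalysed asymmetric conjugate addition to the β-methyl enone so that the quaternary C10 is set by the chiral ligand (antipode chosen for the R product), and O-acetylation of the aluminium enolate fixes the C4–C5 enol regiochemistry (tandem conjugate addition–enolate trapping).

Step 2
Reactants: 5 (R)-3-[4-(benzyloxy)but-1-en-2-yl]-3-methylcyclohex-1-en-1-yl acetate; 6 3-iodoprop-1-ene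
Product: 8 (2S,3R)-3-[4-(benzyloxy)but-1-en-2-yl]-3-methyl-2-(prop-2-en-1-yl)cyclohexan-1-one, via lithium enolate 7 (not isolated)
Conditions: MeLi (2.0 equiv), THF, 0 °C; then 6, DMPU, −78 → 0 °C
Reagents that add atoms: none
Why: MeLi cleaves the enol acetate to the regiodefined lithium enolate, whose C-allylation at C5 (enolate alkylation) should occur anti to the bulkier alkenyl group on C10 to give the 2,3-trans ketone, and C5 stays epimerizable so that step 5 can correct it thermodynamically.

Step 3
Reactants: 8 (2S,3R)-3-[4-(benzyloxy)but-1-en-2-yl]-3-methyl-2-(prop-2-en-1-yl)cyclohexan-1-one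
Product: 9 3-[4-(benzyloxy)-1-hydroxybutan-2-yl]-2-(3-hydroxypropyl)-3-methylcyclohexan-1-ol (ring centres C5 and C10 as in 8; epimer mixture at C4 and C9)
Conditions: BH3·THF (excess), THF, 0 → 22 °C; then NaOH, H2O2, 0 → 22 °C
Reagents that add atoms: hydrogen peroxide, OO
Why: Hydroboration–oxidation adds anti-Markovnikov to the allyl and the 1,1-disubstituted alkene to give both primary alcohols, while reduction of the ketone and the unselective creation of the C9 methine are harmless because step 4 reoxidises C4 and step 8 equilibrates C9.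

Step 4
Reactants: 9 the triol from step 3
Product: 11 methyl 4-(benzyloxy)-2-[(1R,2S)-2-(3-methoxy-3-oxopropyl)-1-methyl-3-oxocyclohexyl]butanoate (C9 epimer mixture), via keto diacid 10 (not isolated)
Conditions: CrO3, H2SO4, H2O, acetone, 0 °C; then Me3SiCHN2, MeOH/toluene, 22 °C
Reagents that add atoms: water, O; trimethylsilyldiazomethane, C[Si](C)(C)C=[N+]=[N-]
Why: Jones oxidation takes the two primary alcohols to carboxylic acids and the ring carbinol back to the ketone (fast oxidation of the secondary alcohol suppresses lactol formation), and trimethylsilyldiazomethane then esterifies both acids.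

Step 5
Reactants: 11 the keto diester from step 4
Product: 12 methyl 4-[2-(benzyloxy)ethyl]-4a-methyl-3,8-dioxodecahydronaphthalene-2-carboxylate (labdane numbering: 4,8-dioxo, CO2CH3 on C7; trans-fused, H-5 anti to CH3-20; C7 and C9 epimer mixtures)
Conditions: KOt-Bu (2.5 equiv), THF, 0 → 25 °C; then aq. HCl
Reagents that add atoms: none
Why: KOt-Bu deprotonates the propanoate arm at C7 and this ester enolate attacks the C8 ester carbonyl; loss of methoxide gives the β-keto ester, which is drained as its stabilised enolate (Dieckmann condensation of a pimelate-type diester is the closest known reaction type). Ring B closes in the 6-(enolexo)-exo-trig mode. C5, α to the free C4 ketone, equilibrates under the same base to the trans ring fusion (H-5 anti to the C10 methyl, the arrangement already favoured by step 2), whereas C7 is stereolabile and disappears in step 8 and C9 is fixed only in step 8. The selectivity needed is acylation of the C7 enolate by the C8 ester rather than (a) attack of a C9 enolate on the arm ester or (b) C-acylation of the ketone at C3; (a) would give a quaternary, non-enolisable β-keto ester and (b) bridged diketones whose acidic carbon is a bridgehead, so under reversible conditions only 12, with an acidic C7–H between two carbonyls, is removed from the equilibria.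

Step 6
Reactants: 12 the β-keto ester from step 5
Product: 13 methyl 4-[2-(benzyloxy)ethyl]-4a-methyl-3-oxo-8-[(trifluoromethanesulfonyl)oxy]-1,2,3,4,4a,5,6,8a-octahydronaphthalene-2-carboxylate (enol triflate at C4, C3=C4; centres as in 12)
Conditions: KN(SiMe3)2 (2.2 equiv), THF, −78 °C; then PhNTf2 (1.1 equiv), −78 → 0 °C; NH4Cl work-up
Reagents that add atoms: N-phenylbis(trifluoromethanesulfonimide), O=S(=O)(N(c1ccccc1)S(=O)(=O)C(F)(F)F)C(F)(F)F
Why: With two equivalents of base the β-keto ester is masked as its stabilised enolate and the C4 ketone is deprotonated kinetically at the C3 methylene (H-5 is tertiary and shielded by the quaternary C10), so that PhNTf2 triflates only the reactive ketone enolate (enol triflate formation), which also fixes C5.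

Step 7
Reactants: 13 the enol triflate from step 6
Product: 14 dimethyl 5-[2-(benzyloxy)ethyl]-4a-methyl-6-oxo-3,4,4a,5,6,7,8,8a-octahydronaphthalene-1,7-dicarboxylate (C19 ester on C4, C3=C4; centres as in 12)
Conditions: Pd(OAc)2 (5 mol %), dppf (6 mol %), CO (1 atm), MeOH, Et3N, DMF, 50 °C
Reagents that add atoms: carbon monoxide, [C-]#[O+]; methanol, CO
Why: Palladium-catalysed methoxycarbonylation of the enol triflate (oxidative addition, CO insertion, methanolysis) introduces C19 at the ester oxidation level without affecting the β-keto ester.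

Step 8
Reactants: 14 the diester from step 7
Product: 16 methyl (4aR,5S,8aS)-5-[2-(benzyloxy)ethyl]-4a-methyl-6-oxo-3,4,4a,5,6,7,8,8a-octahydronaphthalene-1-carboxylate, via C9-epimeric ketone 15 (not isolated)
Conditions: LiCl, DMSO, H2O, 150 °C; then K2CO3 (cat.), MeOH, 40 °C
Reagents that add atoms: none
Why: Krapcho dealkoxycarbonylation removes the activating ester from C7 (chloride demethylation, loss of CO2), and the carbonate treatment then equilibrates C9, now α to the C8 ketone, to the equatorial side chain of the target by thermodynamic control.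

Step 9
Reactants: 16 the ketone from step 8
Product: 17 methyl (4aS,5R,8aS)-5-[2-(benzyloxy)ethyl]-4a-methyl-6-methylidene-3,4,4a,5,6,7,8,8a-octahydronaphthalene-1-carboxylate
Conditions: Ph3PCH3Br, KOt-Bu, toluene, 80 °C
Reagents that add atoms: methyltriphenylphosphonium bromide, C[P+](c1ccccc1)(c1ccccc1)c1ccccc1.[Br-]
Why: Wittig methylenation converts the hindered C8 ketone into the 8(17)-methylene group while the unsaturated ester is inert to the non-stabilised ylide, and any base-induced epimerisation at C9 only returns the thermodynamic epimer.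

Step 10
Reactants: 17 the methylidene ester from step 9
Product: 19 methyl (1R,4aS,5R,8aS)-5-(2-hydroxyethyl)-1,4a-dimethyl-6-methylidenedecahydronaphthalene-1-carboxylate, via dilithium enolate alkoxide 18 (not isolated)
Conditions: Li (6 equiv), NH3(l)/THF, t-BuOH (1 equiv), −78 °C; then MeI (excess), −78 → −33 °C; NH4Cl
Reagents that add atoms: iodomethane, CI
Why: Dissolving-metal reduction (Birch-type reductive alkylation) converts the unsaturated ester into its C4 enolate and cleaves the benzyl ether in the same flask, and iodomethane then attacks the enolate from the face opposite to the axial C10 methyl, so that the new methyl is equatorial and the ester axial (cis to CH3-20) as the target requires.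

Step 11
Reactants: 19 the hydroxy ester from step 10
Product: 20 methyl (1R,4aS,5R,8aS)-5-(2-iodoethyl)-1,4a-dimethyl-6-methylidenedecahydronaphthalene-1-carboxylate
Conditions: I2, PPh3, imidazole, CH2Cl2, 0 → 22 °C
Reagents that add atoms: iodine, II
Why: Appel-type iodination of the unhindered primary alcohol proceeds by SN2 displacement of the oxyphosphonium group and leaves the ester and the alkene untouched.

Step 12
Reactants: 20 the iodide from step 11; 21 2-chlorobuta-1,3-diene
Product: 23 methyl (1R,4aS,5R,8aS)-1,4a-dimethyl-6-methylidene-5-(3-methylidenepent-4-en-1-yl)decahydronaphthalene-1-carboxylate, via dienyl Grignard 22 (not isolated)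
Conditions: 21, Mg, ZnCl2 (cat.), THF, reflux; then 20, Li2CuCl4 (5 mol %), THF, 0 → 22 °C
Reagents that add atoms: none
Why: The Grignard reagent of chloroprene couples with the primary iodide under Li2CuCl4 catalysis (copper-catalysed Kumada-type alkylation) to give the 2-substituted buta-1,3-diene directly, the neopentyl quaternary ester being too hindered to react at 0 °C.

Step 13
Reactants: 23 the triene ester from step 12
Product: 24 [(1R,4aS,5R,8aS)-1,4a-dimethyl-6-methylidene-5-(3-methylidenepent-4-en-1-yl)decahydronaphthalen-1-yl]methanol (ent-labda-8(17),13(16),14-trien-19-ol)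
Conditions: LiAlH4, THF, 0 → 50 °C
Reagents that add atoms: none
Why: Hydride reduction of the methyl ester gives the primary C19 alcohol, and the isolated alkenes and the diene do not react.

Step 14
Reactants: 24 the C19 alcohol from step 13; 25 [bis(2,2,2-trifluoroethoxy)phosphoryl]acetic acid
Product: 26 [(1R,4aS,5R,8aS)-1,4a-dimethyl-6-methylidene-5-(3-methylidenepent-4-en-1-yl)decahydronaphthalen-1-yl]methyl [bis(2,2,2-trifluoroethoxy)phosphoryl]acetate
Conditions: DCC, DMAP (cat.), CH2Cl2, 0 → 22 °C
Reagents that add atoms: none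
Why: Steglich esterification acylates the neopentyl alcohol with the phosphonoacetic acid under neutral conditions.

Step 15
Reactants: 26 the phosphonoacetate from step 14; 27 4-[(tert-butyldimethylsilyl)oxy]benzaldehyde
Product: 29 [(1R,4aS,5R,8aS)-1,4a-dimethyl-6-methylidene-5-(3-methylidenepent-4-en-1-yl)decahydronaphthalen-1-yl]methyl (2Z)-3-(4-hydroxyphenyl)prop-2-enoate, via silyl-protected Z-ester 28 (not isolated)
Conditions: KN(SiMe3)2, 18-crown-6, THF, −78 °C; then 27, −78 °C; then Bu4NF/AcOH, THF, 0 °C, light excluded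
Reagents that add atoms: none
Why: In the Still–Gennari olefination the bis(trifluoroethyl)phosphonate anion with a dissociated potassium counter-ion adds to the aldehyde and the oxaphosphetane collapses under kinetic control to the Z-alkene, and buffered fluoride then frees the phenol without isomerising the Z-cinnamate.

**Compound list**

1 | 4-(benzyloxy)but-1-yne | C#CCCOCc1ccccc1 | starting material
2 | 3-methylcyclohex-2-en-1-one | CC1=CC(=O)CCC1 | starting material
3 | [4-(benzyloxy)but-1-en-2-yl]bis(2-methylpropyl)alane | C=C(CCOCc1ccccc1)[Al](CC(C)C)CC(C)C | intermediate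
4 | bis(2-methylpropyl)aluminium (R)-3-[4-(benzyloxy)but-1-en-2-yl]-3-methylcyclohex-1-en-1-olate | CC(C)C[Al](CC(C)C)OC1=C[C@](C)(C(=C)CCOCc2ccccc2)CCC1 | intermediate
5 | (R)-3-[4-(benzyloxy)but-1-en-2-yl]-3-methylcyclohex-1-en-1-yl acetate | CC(=O)OC1=C[C@](C)(C(=C)CCOCc2ccccc2)CCC1 | intermediate
6 | 3-iodoprop-1-ene | C=CCI | starting material
7 | lithium (R)-3-[4-(benzyloxy)but-1-en-2-yl]-3-methylcyclohex-1-en-1-olate | [Li]OC1=C[C@](C)(C(=C)CCOCc2ccccc2)CCC1 | intermediate
8 | (2S,3R)-3-[4-(benzyloxy)but-1-en-2-yl]-3-methyl-2-(prop-2-en-1-yl)cyclohexan-1-one | O=C1CCC[C@@](C)(C(=C)CCOCc2ccccc2)[C@@H]1CC=C | intermediate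
9 | 3-[4-(benzyloxy)-1-hydroxybutan-2-yl]-2-(3-hydroxypropyl)-3-methylcyclohexan-1-ol (C5, C10 as in 8; C4 and C9 epimers) | OC1CCC[C@@](C)(C(CO)CCOCc2ccccc2)[C@@H]1CCCO | intermediate
10 | 4-(benzyloxy)-2-[(1R,2S)-2-(2-carboxyethyl)-1-methyl-3-oxocyclohexyl]butanoic acid (C9 epimers) | O=C1CCC[C@@](C)(C(C(=O)O)CCOCc2ccccc2)[C@@H]1CCC(=O)O | intermediate
11 | methyl 4-(benzyloxy)-2-[(1R,2S)-2-(3-methoxy-3-oxopropyl)-1-methyl-3-oxocyclohexyl]butanoate (C9 epimers) | O=C1CCC[C@@](C)(C(C(=O)OC)CCOCc2ccccc2)[C@@H]1CCC(=O)OC | intermediate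
12 | methyl 4-[2-(benzyloxy)ethyl]-4a-methyl-3,8-dioxodecahydronaphthalene-2-carboxylate (trans-fused; C7 and C9 epimers) | COC(=O)C1C[C@@H]2C(=O)CCC[C@@]2(C)C(CCOCc3ccccc3)C1=O | intermediate
13 | methyl 4-[2-(benzyloxy)ethyl]-4a-methyl-3-oxo-8-[(trifluoromethanesulfonyl)oxy]-1,2,3,4,4a,5,6,8a-octahydronaphthalene-2-carboxylate | COC(=O)C1C[C@@H]2C(OS(=O)(=O)C(F)(F)F)=CCC[C@@]2(C)C(CCOCc3ccccc3)C1=O | intermediate
14 | dimethyl 5-[2-(benzyloxy)ethyl]-4a-methyl-6-oxo-3,4,4a,5,6,7,8,8a-octahydronaphthalene-1,7-dicarboxylate | COC(=O)C1C[C@@H]2C(C(=O)OC)=CCC[C@@]2(C)C(CCOCc3ccccc3)C1=O | intermediate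
15 | methyl 5-[2-(benzyloxy)ethyl]-4a-methyl-6-oxo-3,4,4a,5,6,7,8,8a-octahydronaphthalene-1-carboxylate (C9 epimers) | O=C1CC[C@@H]2C(C(=O)OC)=CCC[C@@]2(C)C1CCOCc1ccccc1 | intermediate
16 | methyl (4aR,5S,8aS)-5-[2-(benzyloxy)ethyl]-4a-methyl-6-oxo-3,4,4a,5,6,7,8,8a-octahydronaphthalene-1-carboxylate | O=C1CC[C@@H]2C(C(=O)OC)=CCC[C@@]2(C)[C@@H]1CCOCc1ccccc1 | intermediate
17 | methyl (4aS,5R,8aS)-5-[2-(benzyloxy)ethyl]-4a-methyl-6-methylidene-3,4,4a,5,6,7,8,8a-octahydronaphthalene-1-carboxylate | C=C1CC[C@@H]2C(C(=O)OC)=CCC[C@@]2(C)[C@@H]1CCOCc1ccccc1 | intermediate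
18 | dilithium ester enolate alkoxide of the reduced, debenzylated ester | C=C1CC[C@@H]2C(=C(OC)O[Li])CCC[C@@]2(C)[C@@H]1CCO[Li] | intermediate
19 | methyl (1R,4aS,5R,8aS)-5-(2-hydroxyethyl)-1,4a-dimethyl-6-methylidenedecahydronaphthalene-1-carboxylate | C=C1CC[C@@H]2[C@](C)(C(=O)OC)CCC[C@@]2(C)[C@@H]1CCO | intermediate
20 | methyl (1R,4aS,5R,8aS)-5-(2-iodoethyl)-1,4a-dimethyl-6-methylidenedecahydronaphthalene-1-carboxylate | C=C1CC[C@@H]2[C@](C)(C(=O)OC)CCC[C@@]2(C)[C@@H]1CCI | intermediate
21 | 2-chlorobuta-1,3-diene | C=CC(Cl)=C | starting material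
22 | buta-1,3-dien-2-ylmagnesium chloride | C=CC(=C)[Mg]Cl | intermediate
23 | methyl (1R,4aS,5R,8aS)-1,4a-dimethyl-6-methylidene-5-(3-methylidenepent-4-en-1-yl)decahydronaphthalene-1-carboxylate | C=CC(=C)CC[C@@H]1C(=C)CC[C@@H]2[C@](C)(C(=O)OC)CCC[C@@]12C | intermediate
24 | [(1R,4aS,5R,8aS)-1,4a-dimethyl-6-methylidene-5-(3-methylidenepent-4-en-1-yl)decahydronaphthalen-1-yl]methanol | C=CC(=C)CC[C@@H]1C(=C)CC[C@@H]2[C@](C)(CO)CCC[C@@]12C | intermediate
25 | [bis(2,2,2-trifluoroethoxy)phosphoryl]acetic acid | OC(=O)CP(=O)(OCC(F)(F)F)OCC(F)(F)F | starting material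
26 | [(1R,4aS,5R,8aS)-1,4a-dimethyl-6-methylidene-5-(3-methylidenepent-4-en-1-yl)decahydronaphthalen-1-yl]methyl [bis(2,2,2-trifluoroethoxy)phosphoryl]acetate | C=CC(=C)CC[C@@H]1C(=C)CC[C@@H]2[C@](C)(COC(=O)CP(=O)(OCC(F)(F)F)OCC(F)(F)F)CCC[C@@]12C | intermediate
27 | 4-[(tert-butyldimethylsilyl)oxy]benzaldehyde | O=Cc1ccc(O[Si](C)(C)C(C)(C)C)cc1 | starting material
28 | tert-butyldimethylsilyl ether of 29 at the phenol | C=CC(=C)CC[C@@H]1C(=C)CC[C@@H]2[C@](C)(COC(=O)/C=C\c3ccc(O[Si](C)(C)C(C)(C)C)cc3)CCC[C@@]12C | intermediate
29 | [(1R,4aS,5R,8aS)-1,4a-dimethyl-6-methylidene-5-(3-methylidenepent-4-en-1-yl)decahydronaphthalen-1-yl]methyl (2Z)-3-(4-hydroxyphenyl)prop-2-enoate | C=CC(=C)CC[C@@H]1C(=C)CC[C@@H]2[C@](C)(COC(=O)/C=C\c3ccc(O)cc3)CCC[C@@]12C | target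

**Step count and risks**

Total step count: 15. Longest linear sequence: 15 steps (1 and 2 to 29).

Steps most likely to fail:

Step 1. The hydroalumination may give a mixture of internal and terminal alanes, the hindered 1,1-disubstituted alkenyl group may transfer slowly or with eroded facial selectivity, and the aluminium enolate may be acetylated incompletely. The fallback exchanges the roles of the two substituents on C10; it sets out from 1 and comes back to the route at 5. Bromoboration of 1 with B-bromo-9-borabicyclo[3.3.1]nonane and protonolysis with AcOH should give 2-bromo-4-(benzyloxy)but-1-ene F1. Bromine–lithium exchange (t-BuLi) and Stork–Danheiser addition to 3-ethoxycyclohex-2-en-1-one with acidic work-up should give 3-[4-(benzyloxy)but-1-en-2-yl]cyclohex-2-en-1-one F2. Asymmetric 1,4-addition of Me3Al (Cu(OTf)2, chiral N-heterocyclic carbene ligand, which favours 1,4- over 1,6-addition to such dienones) and trapping with Ac2O then returns to 5.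

Step 5. The free ring-A ketone may enter the Claisen manifold (acylation at C3), or the hindered C8 ester may react so slowly that retro-Claisen cleavage and intermolecular condensation take over. The fallback removes the ketone from the enolate manifold; it sets out from 11 and comes back at 12. Ketalisation (ethane-1,2-diol, TsOH, benzene, reflux) should give the dioxolane diester F3. Dieckmann cyclisation (NaH, catalytic MeOH, THF, reflux) should then give the ketal β-keto ester F4. Aqueous HCl in acetone returns to 12, and C5 is equilibrated there with K2CO3/MeOH before step 6.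

Step 10. The ester enolate may be protonated before alkylation, the liberated alkoxide may be O-methylated, or the benzyl ether may be cleaved incompletely. The fallback separates reduction from alkylation; it sets out from 17 and comes back at 19. Li/NH3 with t-BuOH and an NH4Cl quench should give the saturated hydroxy ester F5 (C4 epimers). Deprotonation with LiN(i-Pr)2 (2.2 equiv, THF, −78 °C) to the alkoxide ester enolate and addition of MeI should then give 19 by the same equatorial approach of the electrophile.

Further compounds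
F1 | step 1 | 2-bromo-4-(benzyloxy)but-1-ene | C=C(Br)CCOCc1ccccc1
F2 | step 1 | 3-[4-(benzyloxy)but-1-en-2-yl]cyclohex-2-en-1-one | C=C(CCOCc1ccccc1)C1=CC(=O)CCC1
F3 | step 5 | ethylene ketal of 11 at the ring ketone (C9 epimers) | COC(=O)CC[C@H]1[C@](C)(C(C(=O)OC)CCOCc2ccccc2)CCCC13OCCO3
F4 | step 5 | ethylene ketal of 12 at the C4 ketone (C7 and C9 epimers) | COC(=O)C1C[C@@H]2C3(OCCO3)CCC[C@@]2(C)C(CCOCc4ccccc4)C1=O
F5 | step 10 | methyl (4aR,5R,8aR)-5-(2-hydroxyethyl)-4a-methyl-6-methylidenedecahydronaphthalene-1-carboxylate (C4 epimers) | C=C1CC[C@@H]2C(C(=O)OC)CCC[C@@]2(C)[C@@H]1CCO
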